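In a one-step world, a fed portion of starting material is lost at a steady pace per unit of catalyst, a pseudo-first-order loss. While a steady feed runs, the average portion has sat for half of the elapsed time. So I take a shortcut: I set the fraction of the fed amount still left equal to the exponential of minus pace times catalyst, as a fraction of the charge, times that average sitting time.

| flask | starting material | free catalyst | remark | time |
|---|---|---|---|---|
| west | 0.30 M (fed, over 12 min) | 3.8 mM | run made earlier |  |
| north | 0.30 M (fed, over 12 min) | 15 mM | run made earlier |  |
| flask | 0.30 M (fed, over 12 min) | 7.5 mM |  | 12 min |

| run | time / min | catalyst intermediate A / % | side product / % | target / % | starting material / % | catalyst intermediate B / % |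
|---|---|---|---|---|---|---|
| west | 2.00 | 0.8 | 0.4 | 0.3 | 14.7 | 0.8 |
| west | 4.00 | 0.8 | 0 | 4.2 | 29.9 | 0 |
| west | 6.00 | 0 | 2.3 | 4.4 | 44.0 | 1.3 |
| west | 8.00 | 0 | 2.3 | 5.0 | 55.6 | 0 |
| west | 10.0 | 1.0 | 6.3 | 10.1 | 68.8 | 1.6 |
| north | 0.833 | 0.7 | 0 | 1.0 | 5.0 | 0 |
| north | 1.33 | 0.3 | 0 | 1.9 | 9.2 | 0 |
| north | 2.50 | 0 | 1.9 | 2.7 | 16.3 | 0.6 |
| north | 5.00 | 0 | 1.6 | 11.6 | 26.3 | 0.4 |
| north | 10.0 | 1.2 | 15.1 | 28.0 | 40.6 | 0.7 |

(standard deviation of a reading: 1 percentage point)

* the species in which most of what was charged as starting material, at 12 min sits (starting material / catalyst intermediate A / catalyst intermediate B / side product / target)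
* the largest share itself, whichever of these holds it, in percent of the starting material charged

- percent here means starting material units held: one side product counts as two
- the earlier runs were read with a standard deviation of 1 percentage point
- percentages count the whole charge, also what has not yet gone in

I read the last row of each run. In the west run at 10.0 min, 83.3% has been fed and 68.8% is left, with catalyst at 1.27% of the charge, so the pace reads 3.03 /min. In the north run at 10.0 min, the same 83.3% has been fed but 40.6% is left, with catalyst at 5.00%, so the pace reads 2.88 /min. The catalyst differs by a factor of 3.95, yet the two paces are nearly equal, as readings with a scatter of 1 percentage point. Their mean, 2.95 /min, is my turnover pace: the turnovers per minute of one catalyst facing the whole charge.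

In the flask, catalyst is 2.50% of the charge, and at 12 min the feed of 12 min has ended, so I reckon 64.2% of starting material left. On this reckoning the other species together hold 35.8%, which is less than that, so starting material holds most.

The forecast also says starting material, at 63%, on the ground that “Four times the catalyst gives four times k”.

The flask gives starting material at 64.0%.

    starting material + free catalyst → catalyst intermediate A (k = 15.3 /M/min)
    catalyst intermediate A → catalyst intermediate B (k = 9.80 /min)
    catalyst intermediate B → free catalyst + target (k = 8.33 /min)
    free catalyst → spent catalyst A (k = 0.0366 /min)
    2 catalyst intermediate A → spent catalyst B (k = 23.6 /M/min)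
    starting material + target → side product (k = 0.548 /M/min)

My reckoning for the flask stood at 64.2%. For a neighbour flask with catalyst at 0.633% of the charge, the same pace gives 89.4% left, and that flask holds 88.8% of starting material at 12.0 min. The flask is not at rest at 12 min. Left until 120 min, its starting material falls from 64.0% to 0.153%, and free catalyst falls from 41.4% to 1.58% of the catalyst charged. Target rises from 18.4% to 21.8%, and side product rises from 16.8% to 77.8%.

(The earlier runs and the new flask were computed from invented constants, noise included.)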